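**Plan**

1. Retrosynthesis: remove the C8 acetate, then cut C6–C7. In the carbocycle (C4a, C5, C6, C7, C8, C8a) the C6(=O)–C7(OH)(CH3) α-ketol is an acyl anion at C6 added to a methyl ketone at C7, and C6 is the formyl carbon of a push–pull enal (O2–C3=C4–C4a=C5–C6H=O) standing on C4a of the pyran ring (O2, C1, C8a, C4a, C4, C3).
2. Further cuts: C4a=C5 (formyl olefination of a pyranone carbonyl), O2–C3 (cyclisation of a β-hydroxy ynone), C4–C4a (acetylide on a Weinreb amide), C8–C8a (syn aldol), and the two side-chain C=C bonds (Wittig, Horner–Wadsworth–Emmons).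
3. Forward: the side-chain dienyne and the aldol fragment are joined as an ynone; the pyran ring closes first, the carbocycle second in the carbene-catalysed step; the C8 silyl ether (TBS) is exchanged for acetate at the end.
4. Stereochemistry: the side-chain centre comes from (S)-2-methylbutan-1-ol; C8a and C8 are set together by an (R)-4-benzyloxazolidinone boron syn aldol with 2,2-dimethoxypropanal (the masked C7 ketone); C7 is set in the ring closure by the chair preference of the substrate, reinforced by a chiral triazolium salt.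

Key step: step 14

Numbering: atom labels C1–C8a follow the isochromene numbering of the target throughout.
Assumption: the exocyclic C4a=C5 bond of 23 and 24 is written E (formyl towards C8a) although an equilibrating E/Z mixture is expected, and the (5aR,10bS) antipode of the triazolium salt is written although the matched antipode has to be found by trial of both.

**Route**

Step 1
Reactants: 1 (S)-2-methylbutan-1-ol
Product: 3 ethyl (2E,4S)-2,4-dimethylhex-2-enoate, via (S)-2-methylbutanal 2 (not isolated)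
Conditions: TEMPO (10 mol %), PhI(OAc)2, CH2Cl2, rt; then Ph3P=C(Me)CO2Et, rt
Reagents that add atoms: ethyl 2-(triphenylphosphoranylidene)propanoate, CCOC(=O)C(C)=P(c1ccccc1)(c1ccccc1)c1ccccc1
Why: Oxoammonium oxidation gives the α-branched aldehyde under non-basic conditions and the stabilised ylide traps it at once in an E-selective Wittig olefination, so the (S)-centre should not be exposed to enolisation.

Step 2
Reactants: 3 ethyl (2E,4S)-2,4-dimethylhex-2-enoate
Product: 4 (2E,4S)-2,4-dimethylhex-2-en-1-ol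
Conditions: DIBAL-H (2.2 equiv), CH2Cl2, −78 °C; aq. Rochelle salt
Reagents that add atoms: none
Why: DIBAL-H 1,2-reduction of an enoate to the allylic alcohol leaves the alkene geometry and the stereocentre untouched.

Step 3
Reactants: 4 (2E,4S)-2,4-dimethylhex-2-en-1-ol
Product: 5 (2E,4S)-2,4-dimethylhex-2-enal
Conditions: MnO2, CH2Cl2, rt
Reagents that add atoms: none
Why: Manganese dioxide oxidation is selective for the allylic alcohol and should give the volatile enal without E/Z isomerisation.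

Step 4
Reactants: 5 (2E,4S)-2,4-dimethylhex-2-enal
Product: 7 (3E,5E,7S)-5,7-dimethylnona-3,5-dien-1-yne, via silyl dienyne 6 (not isolated)
Conditions: (EtO)2P(O)CH2C≡CTMS, LiHMDS, THF, −78 → 0 °C; then K2CO3, MeOH, rt
Reagents that add atoms: diethyl [3-(trimethylsilyl)prop-2-yn-1-yl]phosphonate, CCOP(=O)(OCC)CC#C[Si](C)(C)C
Why: Horner–Wadsworth–Emmons olefination with the lithiated silylpropargyl phosphonate should form the new C=C bond with E selectivity, and methanolysis of the alkynylsilane in the same flask frees the terminal alkyne.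

Step 5
Reactants: 8 methyl 2,2-dimethoxypropanoate
Product: 9 2,2-dimethoxypropanal
Conditions: DIBAL-H (1.05 equiv), CH2Cl2, −78 °C; MeOH, aq. Rochelle salt
Reagents that add atoms: none
Why: Partial DIBAL-H reduction of an α,α-dialkoxy ester stops at the chelated aluminium hemiacetal at −78 °C and should release the non-enolisable aldehyde on work-up.

Step 6
Reactants: 10 3-(benzyloxy)propanoic acid; 11 (R)-4-benzyloxazolidin-2-one
Product: 13 (R)-4-benzyl-3-[3-(benzyloxy)propanoyl]oxazolidin-2-one, via mixed pivalic anhydride 12 (not isolated)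
Conditions: PivCl, Et3N, THF, −20 °C; then 11, LiCl, −20 °C → rt
Reagents that add atoms: none
Why: N-Acylation of the oxazolidinone through the mixed pivalic anhydride under LiCl/Et3N is the standard one-flask preparation of such imides.

Step 7
Reactants: 13 (R)-4-benzyl-3-[3-(benzyloxy)propanoyl]oxazolidin-2-one; 9 2,2-dimethoxypropanal
Product: 15 (4R)-4-benzyl-3-[(2R,3R)-2-[(benzyloxy)methyl]-3-hydroxy-4,4-dimethoxypentanoyl]oxazolidin-2-one, via boron Z-enolate 14 (not isolated)
Conditions: Bu2BOTf, Et3N, CH2Cl2, −78 → 0 °C; then 9, −78 → 0 °C; pH 7 buffer, MeOH, 30% H2O2, 0 °C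
Reagents that add atoms: none
Why: Evans syn aldol: the Z(O) dibutylboron enolate reacts through a Zimmerman–Traxler chair on the face away from the auxiliary benzyl group, which with the (R)-auxiliary should set C8a and C8 as (2R,3R), that is C1 and O8 syn along the C4a–C8a–C8–C7 chain as the target requires.

Step 8
Reactants: 15 (4R)-4-benzyl-3-[(2R,3R)-2-[(benzyloxy)methyl]-3-hydroxy-4,4-dimethoxypentanoyl]oxazolidin-2-one
Product: 16 (2R,3R)-2-[(benzyloxy)methyl]-3-hydroxy-N,4,4-trimethoxy-N-methylpentanamide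
Conditions: MeNHOMe·HCl, AlMe3, CH2Cl2, −20 → 0 °C; aq. Rochelle salt
Reagents that add atoms: N,O-dimethylhydroxylamine hydrochloride, CNOC.Cl
Why: Aluminium amide transamination of a β-hydroxy imide, assisted by the aluminium alkoxide, should give the Weinreb amide and release the auxiliary without touching C8a.

Step 9
Reactants: 16 (2R,3R)-2-[(benzyloxy)methyl]-3-hydroxy-N,4,4-trimethoxy-N-methylpentanamide
Product: 17 (2R,3R)-2-[(benzyloxy)methyl]-3-[(tert-butyldimethylsilyl)oxy]-N,4,4-trimethoxy-N-methylpentanamide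
Conditions: TBSOTf, 2,6-lutidine, CH2Cl2, −78 → 0 °C
Reagents that add atoms: tert-butyldimethylsilyl trifluoromethanesulfonate, CC(C)(C)[Si](C)(C)OS(=O)(=O)C(F)(F)F
Why: Silyl triflate silylation copes with the hindered secondary hydroxyl, and TBS rather than TES is chosen so that the C8 ether outlasts the aqueous acid of step 13.

Step 10
Reactants: 17 (2R,3R)-2-[(benzyloxy)methyl]-3-[(tert-butyldimethylsilyl)oxy]-N,4,4-trimethoxy-N-methylpentanamide
Product: 18 (2R,3R)-3-[(tert-butyldimethylsilyl)oxy]-2-(hydroxymethyl)-N,4,4-trimethoxy-N-methylpentanamide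
Conditions: H2 (1 atm), Pd/C, EtOAc, rt
Reagents that add atoms: none
Why: Hydrogenolysis of the benzyl ether under neutral conditions frees the C1 hydroxyl before any alkene is present, and the silyl ether, the ketal and the amide N–O bond should be inert.

Step 11
Reactants: 7 (3E,5E,7S)-5,7-dimethylnona-3,5-dien-1-yne; 18 (2R,3R)-3-[(tert-butyldimethylsilyl)oxy]-2-(hydroxymethyl)-N,4,4-trimethoxy-N-methylpentanamide
Product: 20 (3R,4R,8E,10E,12S)-3-[(tert-butyldimethylsilyl)oxy]-4-(hydroxymethyl)-2,2-dimethoxy-10,12-dimethyltetradeca-8,10-dien-6-yn-5-one, via lithium acetylide 19 (not isolated)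
Conditions: 7 (2.5 equiv), n-BuLi, THF, −78 °C; then 18, −78 → −20 °C; aq. NH4Cl
Reagents that add atoms: none
Why: Acetylide addition to a Weinreb amide stops at the chelated tetrahedral adduct and gives the ynone on quench; the excess acetylide takes up the hydroxyl proton and the surplus alkyne is recovered.

Step 12
Reactants: 20 (3R,4R,8E,10E,12S)-3-[(tert-butyldimethylsilyl)oxy]-4-(hydroxymethyl)-2,2-dimethoxy-10,12-dimethyltetradeca-8,10-dien-6-yn-5-one
Product: 21 (3R)-3-[(1R)-1-[(tert-butyldimethylsilyl)oxy]-2,2-dimethoxypropyl]-6-[(1E,3E,5S)-3,5-dimethylhepta-1,3-dien-1-yl]-2,3-dihydro-4H-pyran-4-one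
Conditions: Ph3PAuNTf2 (5 mol %), CH2Cl2, rt
Reagents that add atoms: none
Why: Gold(I)-catalysed 6-endo-dig cycloisomerisation of a β-hydroxy ynone (intramolecular oxa-Michael addition to C3) is an established entry to 2,3-dihydro-4H-pyran-4-ones and runs under neutral conditions that should spare the ketal and C8a.

Step 13
Reactants: 21 (3R)-3-[(1R)-1-[(tert-butyldimethylsilyl)oxy]-2,2-dimethoxypropyl]-6-[(1E,3E,5S)-3,5-dimethylhepta-1,3-dien-1-yl]-2,3-dihydro-4H-pyran-4-one
Product: 24 (2E)-2-[(3R)-3-[(1R)-1-[(tert-butyldimethylsilyl)oxy]-2-oxopropyl]-6-[(1E,3E,5S)-3,5-dimethylhepta-1,3-dien-1-yl]-2,3-dihydro-4H-pyran-4-ylidene]acetaldehyde, via ethoxyvinyl carbinol 22 (not isolated), via ketal enal 23 (not isolated)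
Conditions: (Z)-BrCH=CHOEt, n-BuLi, THF, −78 °C; then 21, −78 °C; then 1 M aq. HCl, THF, 0 °C → rt
Reagents that add atoms: (Z)-1-bromo-2-ethoxyethene, Br/C=C\OCC; water, O
Why: 1,2-Addition of (Z)-2-ethoxyvinyllithium to the vinylogous ester carbonyl (the addition used in Stork–Danheiser sequences on α′-substituted 3-alkoxy enones) followed by acid-induced allylic transposition of the 3-ethoxyallyl carbinol is the established two-carbon formyl olefination of ketones; the same acid hydrolyses the dimethyl ketal, the cyclic push–pull dienal is the thermodynamic sink of the cation manifold, and the hindered TBS ether should persist.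

Step 14
Reactants: 24 (2E)-2-[(3R)-3-[(1R)-1-[(tert-butyldimethylsilyl)oxy]-2-oxopropyl]-6-[(1E,3E,5S)-3,5-dimethylhepta-1,3-dien-1-yl]-2,3-dihydro-4H-pyran-4-ylidene]acetaldehyde
Product: 25 (7R,8R,8aR)-8-[(tert-butyldimethylsilyl)oxy]-3-[(1E,3E,5S)-3,5-dimethylhepta-1,3-dien-1-yl]-7-hydroxy-7-methyl-1,7,8,8a-tetrahydro-6H-isochromen-6-one
Conditions: (5aR,10bS)-aminoindanol-derived N-C6F5 triazolium tetrafluoroborate (10 mol %), i-Pr2NEt (20 mol %), toluene, rt → 40 °C
Reagents that add atoms: none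
Why: Proposed new method: the triazolylidene adds to the formyl carbon C6 of the push–pull enal, proton transfer gives the Breslow intermediate, and this acyl anion equivalent attacks the C7 ketone before the carbene is expelled, leaving the C6 ketone conjugated with the dienol ether; the closest known reactions are the enantioselective intramolecular aldehyde–ketone crossed benzoin of aryl and alkyl aldehydes and the acyl-anion (Stetter, aza-benzoin) chemistry of enals under triazolylidene catalysis, a vinylogous formate donor being untested. The carbocycle closes in a 6-exo-trig mode, whereas the homoenolate carbon C4a is fully substituted and could only close a four-membered ring. The new centre C7 is set in a chair-like transition state in which the C6–C7 bond forms anti to the equatorial C8–O bond (Felkin–Anh arrangement) and the ketone methyl sits equatorial away from C8a, and the chiral pocket of the catalyst is chosen to reinforce this face. The step needs acyl-anion reactivity rather than β-protonation, which aprotic conditions and the hindered, donor-substituted β-carbon should favour, and it needs the E-enal, which the easily rotating push–pull alkene can supply from either isomer. The α-silyloxy group makes the ketone a better acceptor and, being a poor leaving group, should resist elimination towards C8a.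

Step 15
Reactants: 25 (7R,8R,8aR)-8-[(tert-butyldimethylsilyl)oxy]-3-[(1E,3E,5S)-3,5-dimethylhepta-1,3-dien-1-yl]-7-hydroxy-7-methyl-1,7,8,8a-tetrahydro-6H-isochromen-6-one
Product: 26 (7R,8R,8aR)-3-[(1E,3E,5S)-3,5-dimethylhepta-1,3-dien-1-yl]-7,8-dihydroxy-7-methyl-1,7,8,8a-tetrahydro-6H-isochromen-6-one
Conditions: HF·pyridine, pyridine, THF, 0 °C → rt
Reagents that add atoms: none
Why: Buffered HF·pyridine desilylation avoids free base, so the tertiary α-ketol and the acidic C8a–H of the dienone should survive.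

Step 16
Reactants: 26 (7R,8R,8aR)-3-[(1E,3E,5S)-3,5-dimethylhepta-1,3-dien-1-yl]-7,8-dihydroxy-7-methyl-1,7,8,8a-tetrahydro-6H-isochromen-6-one
Product: 27 (7R,8R,8aR)-3-[(1E,3E,5S)-3,5-dimethylhepta-1,3-dien-1-yl]-7-hydroxy-7-methyl-6-oxo-6,7,8,8a-tetrahydro-1H-isochromen-8-yl acetate (8-acetyldechloroisochromophilone III)
Conditions: Ac2O, pyridine, DMAP (cat.), CH2Cl2, 0 °C
Reagents that add atoms: acetic anhydride, CC(=O)OC(C)=O
Why: DMAP-catalysed acylation should take the secondary C8 hydroxyl and leave the tertiary C7 hydroxyl free at 0 °C.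

**Compound list**

1 | (S)-2-methylbutan-1-ol | CC[C@H](C)CO | starting material
2 | (S)-2-methylbutanal | CC[C@H](C)C=O | intermediate (not isolated)
3 | ethyl (2E,4S)-2,4-dimethylhex-2-enoate | CCOC(=O)/C(C)=C/[C@@H](C)CC | intermediate
4 | (2E,4S)-2,4-dimethylhex-2-en-1-ol | OC/C(C)=C/[C@@H](C)CC | intermediate
5 | (2E,4S)-2,4-dimethylhex-2-enal | O=C/C(C)=C/[C@@H](C)CC | intermediate
6 | trimethyl[(3E,5E,7S)-5,7-dimethylnona-3,5-dien-1-yn-1-yl]silane | C[Si](C)(C)C#C/C=C/C(C)=C/[C@@H](C)CC | intermediate (not isolated)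
7 | (3E,5E,7S)-5,7-dimethylnona-3,5-dien-1-yne | C#C/C=C/C(C)=C/[C@@H](C)CC | intermediate
8 | methyl 2,2-dimethoxypropanoate | COC(=O)C(C)(OC)OC | starting material
9 | 2,2-dimethoxypropanal | O=CC(C)(OC)OC | intermediate
10 | 3-(benzyloxy)propanoic acid | OC(=O)CCOCc1ccccc1 | starting material
11 | (R)-4-benzyloxazolidin-2-one | O=C1N[C@H](Cc2ccccc2)CO1 | starting material
12 | 3-(benzyloxy)propanoic pivalic anhydride | CC(C)(C)C(=O)OC(=O)CCOCc1ccccc1 | intermediate (not isolated)
13 | (R)-4-benzyl-3-[3-(benzyloxy)propanoyl]oxazolidin-2-one | O=C(CCOCc1ccccc1)N1[C@H](Cc2ccccc2)COC1=O | intermediate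
14 | (R)-4-benzyl-3-[(Z)-3-(benzyloxy)-1-[(dibutylboranyl)oxy]prop-1-en-1-yl]oxazolidin-2-one | CCCCB(CCCC)O/C(=C\COCc1ccccc1)N1[C@H](Cc2ccccc2)COC1=O | intermediate (not isolated)
15 | (4R)-4-benzyl-3-[(2R,3R)-2-[(benzyloxy)methyl]-3-hydroxy-4,4-dimethoxypentanoyl]oxazolidin-2-one | O=C([C@H](COCc1ccccc1)[C@@H](O)C(C)(OC)OC)N1[C@H](Cc2ccccc2)COC1=O | intermediate
16 | (2R,3R)-2-[(benzyloxy)methyl]-3-hydroxy-N,4,4-trimethoxy-N-methylpentanamide | CON(C)C(=O)[C@H](COCc1ccccc1)[C@@H](O)C(C)(OC)OC | intermediate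
17 | (2R,3R)-2-[(benzyloxy)methyl]-3-[(tert-butyldimethylsilyl)oxy]-N,4,4-trimethoxy-N-methylpentanamide | CON(C)C(=O)[C@H](COCc1ccccc1)[C@@H](O[Si](C)(C)C(C)(C)C)C(C)(OC)OC | intermediate
18 | (2R,3R)-3-[(tert-butyldimethylsilyl)oxy]-2-(hydroxymethyl)-N,4,4-trimethoxy-N-methylpentanamide | CON(C)C(=O)[C@H](CO)[C@@H](O[Si](C)(C)C(C)(C)C)C(C)(OC)OC | intermediate
19 | lithium (3E,5E,7S)-5,7-dimethylnona-3,5-dien-1-yn-1-ide | [Li]C#C/C=C/C(C)=C/[C@@H](C)CC | intermediate (not isolated)
20 | (3R,4R,8E,10E,12S)-3-[(tert-butyldimethylsilyl)oxy]-4-(hydroxymethyl)-2,2-dimethoxy-10,12-dimethyltetradeca-8,10-dien-6-yn-5-one | CC[C@H](C)/C=C(C)/C=C/C#CC(=O)[C@H](CO)[C@@H](O[Si](C)(C)C(C)(C)C)C(C)(OC)OC | intermediate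
21 | (3R)-3-[(1R)-1-[(tert-butyldimethylsilyl)oxy]-2,2-dimethoxypropyl]-6-[(1E,3E,5S)-3,5-dimethylhepta-1,3-dien-1-yl]-2,3-dihydro-4H-pyran-4-one | CC[C@H](C)/C=C(C)/C=C/C1=CC(=O)[C@H](CO1)[C@@H](O[Si](C)(C)C(C)(C)C)C(C)(OC)OC | intermediate
22 | (3R)-3-[(1R)-1-[(tert-butyldimethylsilyl)oxy]-2,2-dimethoxypropyl]-6-[(1E,3E,5S)-3,5-dimethylhepta-1,3-dien-1-yl]-4-[(Z)-2-ethoxyethenyl]-3,4-dihydro-2H-pyran-4-ol (C4 epimers, as lithium alkoxide before the acid) | CC[C@H](C)/C=C(C)/C=C/C1=CC(O)(/C=C\OCC)[C@H](CO1)[C@@H](O[Si](C)(C)C(C)(C)C)C(C)(OC)OC | intermediate (not isolated)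
23 | (2E)-2-[(3R)-3-[(1R)-1-[(tert-butyldimethylsilyl)oxy]-2,2-dimethoxypropyl]-6-[(1E,3E,5S)-3,5-dimethylhepta-1,3-dien-1-yl]-2,3-dihydro-4H-pyran-4-ylidene]acetaldehyde | CC[C@H](C)/C=C(C)/C=C/C1=C/C(=C/C=O)[C@H](CO1)[C@@H](O[Si](C)(C)C(C)(C)C)C(C)(OC)OC | intermediate (not isolated)
24 | (2E)-2-[(3R)-3-[(1R)-1-[(tert-butyldimethylsilyl)oxy]-2-oxopropyl]-6-[(1E,3E,5S)-3,5-dimethylhepta-1,3-dien-1-yl]-2,3-dihydro-4H-pyran-4-ylidene]acetaldehyde (formyl group on the C8a side) | CC[C@H](C)/C=C(C)/C=C/C1=C/C(=C/C=O)[C@H](CO1)[C@@H](O[Si](C)(C)C(C)(C)C)C(C)=O | intermediate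
25 | (7R,8R,8aR)-8-[(tert-butyldimethylsilyl)oxy]-3-[(1E,3E,5S)-3,5-dimethylhepta-1,3-dien-1-yl]-7-hydroxy-7-methyl-1,7,8,8a-tetrahydro-6H-isochromen-6-one | CC[C@H](C)/C=C(C)/C=C/C1=CC2=CC(=O)[C@](C)(O)[C@H](O[Si](C)(C)C(C)(C)C)[C@H]2CO1 | intermediate
26 | (7R,8R,8aR)-3-[(1E,3E,5S)-3,5-dimethylhepta-1,3-dien-1-yl]-7,8-dihydroxy-7-methyl-1,7,8,8a-tetrahydro-6H-isochromen-6-one | CC[C@H](C)/C=C(C)/C=C/C1=CC2=CC(=O)[C@](C)(O)[C@H](O)[C@H]2CO1 | intermediate
27 | (7R,8R,8aR)-3-[(1E,3E,5S)-3,5-dimethylhepta-1,3-dien-1-yl]-7-hydroxy-7-methyl-6-oxo-6,7,8,8a-tetrahydro-1H-isochromen-8-yl acetate | CC[C@H](C)/C=C(C)/C=C/C1=CC2=CC(=O)[C@](C)(O)[C@H](OC(C)=O)[C@H]2CO1 | target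

**Count**

Total: 16 steps. Longest linear sequence: 11 steps (steps 6–16 from 10 and 11; equally steps 5 and 7–16 from 8).

**Steps most likely to fail**

Step 14. The carbene may engage the deactivated, vinylogous-formate aldehyde only slowly, or divert through β-protonation to an unproductive acyl azolium, or close onto the C7 ketone with poor facial selectivity. The fallback uses known chemistry, sets out from 21 and comes back at 25. Pyridinium p-toluenesulfonate in wet acetone would free the methyl ketone F1. 1-Ethoxyvinyllithium (ethyl vinyl ether, t-BuLi, THF, −78 °C) would add to this more electrophilic α-silyloxy ketone in the Felkin–Anh sense, anti to the C8–O bond, to give the 7R ethoxyvinyl carbinol F2. Dilute acid on work-up would hydrolyse the enol ether to the α-hydroxy methyl ketone F3. Base-mediated intramolecular aldol condensation (KOt-Bu, t-BuOH–THF, 0 °C) of the new acetyl group onto the pyranone carbonyl, through the aldol F4, would then close the carbocycle at C4a=C5 and give 25.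

Step 13. Enolisation towards C8a or slow 1,2-addition at the hindered vinylogous ester carbonyl may compete, and the hydrolysis may drift to ring-opened hydroxy enones or lose the silyl ether. The fallback sets out from 21 and comes back at 24. The smaller, less basic lithium ethoxyacetylide (ethoxyacetylene, n-BuLi, THF, −78 °C) would give the ethoxyalkynyl carbinol F5. Dilute H2SO4 in THF would effect Meyer–Schuster rearrangement and ketal hydrolysis to the keto ester F6. DIBAL-H (CH2Cl2, −78 °C) would reduce ester and ketone to the diol F7, and Dess–Martin periodinane (NaHCO3, CH2Cl2) would oxidise both hydroxyls to give 24.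

Step 8. The aluminium amide may ionise or methylate the dimethyl ketal held next to the aluminium alkoxide, or cause retro-aldol cleavage of the hindered adduct. The fallback sets out from 15 and comes back at 16. Lithium hydroperoxide (LiOH, H2O2, THF–H2O, 0 °C) would cleave the auxiliary to the β-hydroxy acid F8, which carbodiimide coupling (MeNHOMe·HCl, EDC·HCl, HOBt, i-Pr2NEt, CH2Cl2) would convert into 16 without any Lewis acid.

**Further compounds**

F1 | step 14 | (3R)-3-[(1R)-1-[(tert-butyldimethylsilyl)oxy]-2-oxopropyl]-6-[(1E,3E,5S)-3,5-dimethylhepta-1,3-dien-1-yl]-2,3-dihydro-4H-pyran-4-one | CC[C@H](C)/C=C(C)/C=C/C1=CC(=O)[C@H](CO1)[C@@H](O[Si](C)(C)C(C)(C)C)C(C)=O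
F2 | step 14 | (3R)-3-[(1R,2R)-1-[(tert-butyldimethylsilyl)oxy]-3-ethoxy-2-hydroxy-2-methylbut-3-en-1-yl]-6-[(1E,3E,5S)-3,5-dimethylhepta-1,3-dien-1-yl]-2,3-dihydro-4H-pyran-4-one | CC[C@H](C)/C=C(C)/C=C/C1=CC(=O)[C@H](CO1)[C@@H](O[Si](C)(C)C(C)(C)C)[C@@](C)(O)C(=C)OCC
F3 | step 14 | (3R)-3-[(1R,2R)-1-[(tert-butyldimethylsilyl)oxy]-2-hydroxy-2-methyl-3-oxobutyl]-6-[(1E,3E,5S)-3,5-dimethylhepta-1,3-dien-1-yl]-2,3-dihydro-4H-pyran-4-one | CC[C@H](C)/C=C(C)/C=C/C1=CC(=O)[C@H](CO1)[C@@H](O[Si](C)(C)C(C)(C)C)[C@@](C)(O)C(C)=O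
F4 | step 14 | (7R,8R,8aR)-8-[(tert-butyldimethylsilyl)oxy]-3-[(1E,3E,5S)-3,5-dimethylhepta-1,3-dien-1-yl]-4a,7-dihydroxy-7-methyl-4a,5,8,8a-tetrahydro-1H-isochromen-6(7H)-one (4a epimers) | CC[C@H](C)/C=C(C)/C=C/C1=CC2(O)CC(=O)[C@](C)(O)[C@H](O[Si](C)(C)C(C)(C)C)[C@H]2CO1
F5 | step 13 | (3R)-3-[(1R)-1-[(tert-butyldimethylsilyl)oxy]-2,2-dimethoxypropyl]-6-[(1E,3E,5S)-3,5-dimethylhepta-1,3-dien-1-yl]-4-(ethoxyethynyl)-3,4-dihydro-2H-pyran-4-ol (C4 epimers) | CC[C@H](C)/C=C(C)/C=C/C1=CC(O)(C#COCC)[C@H](CO1)[C@@H](O[Si](C)(C)C(C)(C)C)C(C)(OC)OC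
F6 | step 13 | ethyl (2E)-2-[(3R)-3-[(1R)-1-[(tert-butyldimethylsilyl)oxy]-2-oxopropyl]-6-[(1E,3E,5S)-3,5-dimethylhepta-1,3-dien-1-yl]-2,3-dihydro-4H-pyran-4-ylidene]acetate | CC[C@H](C)/C=C(C)/C=C/C1=C/C(=C/C(=O)OCC)[C@H](CO1)[C@@H](O[Si](C)(C)C(C)(C)C)C(C)=O
F7 | step 13 | (2E)-2-[(3R)-3-[(1R)-1-[(tert-butyldimethylsilyl)oxy]-2-hydroxypropyl]-6-[(1E,3E,5S)-3,5-dimethylhepta-1,3-dien-1-yl]-2,3-dihydro-4H-pyran-4-ylidene]ethan-1-ol (carbinol epimers) | CC[C@H](C)/C=C(C)/C=C/C1=C/C(=C/CO)[C@H](CO1)[C@@H](O[Si](C)(C)C(C)(C)C)C(C)O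
F8 | step 8 | (2R,3R)-2-[(benzyloxy)methyl]-3-hydroxy-4,4-dimethoxypentanoic acid | OC(=O)[C@H](COCc1ccccc1)[C@@H](O)C(C)(OC)OC
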